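Over 3.0 min the free monomer of this flask goes two ways, and I wanted one integrated rate for the way into chains.

| flask | free monomer | transfer agent | protic impurity | initiator | remark | time |
|---|---|---|---|---|---|---|
| theta | 3 M | 0.090 M | 0.075 M | 6.7 mol% | run made earlier |  |
| eta | 3 M | 0.090 M | 0.30 M | 6.7 mol% | run made earlier |  |
| delta | 3 M | 0.090 M | 0.15 M | 3.4 mol% | run made earlier |  |
| flask | 3.0 M | 0.0900 M | 0.150 M | 6.7 mol% |  | 3.0 min |

| run | time / min | monomer in chains / % | free monomer / % |
|---|---|---|---|
| theta | 0.250 | 3 | 95 |
| theta | 0.333 | 0 | 90 |
| theta | 0.500 | 9 | 94 |
| theta | 0.833 | 6 | 92 |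
| theta | 1.33 | 8 | 84 |
| theta | 2.00 | 18 | 81 |
| theta | 3.00 | 23 | 72 |
| eta | 0.167 | 2 | 90 |
| eta | 0.500 | 8 | 84 |
| eta | 0.833 | 5 | 81 |
| eta | 1.33 | 14 | 75 |
| eta | 2.00 | 17 | 76 |
| eta | 2.50 | 19 | 69 |
| eta | 3.00 | 24 | 66 |
| delta | 0.667 | 2 | 91 |
| delta | 1.33 | 7 | 86 |
| delta | 2.00 | 9 | 86 |
| delta | 2.50 | 13 | 84 |
| delta | 3.00 | 12 | 84 |

(standard deviation of a reading: 2 percentage points)

- the average divides the monomer in chains by the number of chains begun, living and dead together
- candidate steps: free monomer + initiator -> living end + monomer in chains; free monomer + living end -> monomer in chains + living end; living end + transfer agent -> dead chain; protic impurity + free monomer -> quenched substrate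
- the earlier runs do not show the number of chains; that part of a forecast is a guess

* average number of monomer units in a chain (chains begun, living or dead) at 3.0 min
* part of the free monomer that has reacted at 3.0 min

My first step was the protic impurity: I let it take its equivalent of free monomer at the start, 5.00 % of the charge in this flask. The unaccounted part at the last reading, itself read with scatter, was 5.00 % in theta and 10.0 % in eta, against impurity equivalents of 2.50 % and 10.0 %, so the gap rose with the impurity charge, but only roughly in step with it. For the rest I integrated d[free monomer]/dt = −k[sites][free monomer], which gives ln([free monomer] after the impurity / [free monomer]) = k[initiator charged]t.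

One objection is that the sites are living ends, and the initiator must first become them. But eta read 8 % in chains at 0.500 min and theta 9 % at 0.500 min, and I saw no lag beyond the scatter of 2 percentage points, so I counted the initiator as a site from the start. Another objection is that the transfer agent removes sites, but [transfer agent] was 0.090 M in each run, so that loss sits inside k as read. The last readings of the three runs, pooled, gave 0.487 /M/min for k, the chain constant: the logarithmic loss of free monomer per molar of initiator charged and per minute. For this flask my estimate was 70.8 % free monomer remaining, so a c of 29.2 %.

Dividing by the charge would assume that every initiator began a chain. I assumed the same k for the step of initiator with free monomer, and with a mean [free monomer] of 2.49 M my estimate was 2.64 % of the initiator remaining, so my dp was 3.71.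

The forecast gave c as 29 % (26.5 % to 31.5 %) and a dp of 4.3 (3.5 to 7), above mine, adding “This part is a guess”. The flask gave 29.1 % and a dp of 3.68.

    free monomer + initiator → living end + monomer in chains (k = 0.500 /M/min)
    free monomer + living end → monomer in chains + living end, rate k2*[living end]*[free monomer] (k = 0.500 /M/min)
    living end + transfer agent → dead chain (kL = 0.430 /M/min)
    protic impurity + free monomer → quenched substrate (k = 3.00 /M/min)

I ran the same reckoning on the neighbouring flask with 1.8 M of free monomer, the same loading, [protic impurity] and time. There [initiator charged] was 0.121 M and the impurity's share 8.33 %, which gave 76.9 % free monomer left and c of 23.1 %. A mean [free monomer] of 1.52 M gave an estimate of 10.9 % of the initiator remaining, so dp came to 2.48. That neighbouring flask gave 77 % free monomer, 10 % initiator, c of 23.2 % and a dp of 2.47.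

The numbers in the tables were computed for substances that don't exist; scatter was added.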